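**Retrosynthetic overview**
1. Feature: ring carbons C3 and C6 are 1,4-related oxygenated carbons on either side of the C4=C5 methyl enol ether. Both C–O bonds are traced to O2 added across the termini of the 2-methoxycyclohexa-1,3-diene 12, and the endoperoxide is opened to the 4-hydroxy-3-methoxy enone 15.
2. After the key step: 15 ⇒ C6 acetate 16 ⇒ C2 selenide 18 ⇒ C3 alcohol 19 (hydride) ⇒ C1=C2 by selenoxide syn-elimination (target 21).
3. Before the key step: 12 ⇐ enone 10 through its dimethyl ketal 11 (loss of methanol toward C6); 10 ⇐ enal 6 + tert-butyl acetoacetate (organocatalytic Michael addition, aldol condensation, decarboxylation; sets C1).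
4. 6 ⇐ cross-metathesis of the (R)-homoallylic acetate 4 with acrolein; 4 ⇐ asymmetric allylboration of dodecanal.
5. Ring order: the carbocycle (the only ring of the target) is closed in step 4; the 1,2-dioxine ring of endoperoxide 14 is closed and reopened within step 7.

Key step: step 7

Remark: ring locants of the target (C1 side-chain carbon, C2, C3 hydroxyl, C4, C5 methoxy, C6 acetoxy) are used for all ring compounds. The target SMILES is read as side-chain carbinol R, C3 S, C6 S, that is, with the C3 hydroxyl trans to the C6 acetoxy group.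

**Route**

Step 1
Reactants: 1 dodecanal; 2 (−)-B-allyldiisopinocampheylborane (from (+)-α-pinene)
Product: 3 (4R)-pentadec-1-en-4-ol
Conditions: 2 (1 M in pentane), Et2O, −78 °C to rt; then 3 M NaOH, 30% H2O2, reflux
Reagents that add atoms: none
Why: Brown asymmetric allylboration through a closed chair (Zimmerman–Traxler) transition state, in which the isopinocampheyl groups derived from (+)-α-pinene direct the allyl group to the Si face of an n-alkanal and so set the carbinol centre as R (the side-chain centre of the target).

Step 2
Reactants: 3 (4R)-pentadec-1-en-4-ol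
Product: 4 (4R)-pentadec-1-en-4-yl acetate
Conditions: Ac2O, pyridine, DMAP (cat.), CH2Cl2, 0 °C to rt
Reagents that add atoms: acetic anhydride, CC(=O)OC(C)=O
Why: DMAP-catalysed O-acylation of a secondary alcohol; the acetate is the side-chain ester of the target and is carried through because no later step uses a strong base, a strong nucleophile or a hydride at a temperature at which it would be cleaved.

Step 3
Reactants: 4 (4R)-pentadec-1-en-4-yl acetate; 5 acrolein
Product: 6 (2E,5R)-1-oxohexadec-2-en-5-yl acetate
Conditions: acrolein (4 equiv), second-generation Hoveyda–Grubbs catalyst RuCl2(H2IMes)(=CH-C6H4-2-OiPr) (3 mol%), CH2Cl2, 40 °C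
Reagents that add atoms: none
Why: Olefin cross-metathesis of a terminal alkene with an excess of the electron-poor partner acrolein, which does not readily homodimerize, should give the E enal with loss of ethene; the remote acetate is inert.

Step 4
Reactants: 6 (2E,5R)-1-oxohexadec-2-en-5-yl acetate; 7 tert-butyl acetoacetate
Product: 10 (2R)-1-[(1S)-5-oxocyclohex-3-en-1-yl]tridecan-2-yl acetate, via Michael adduct 8 (not isolated), via cyclohexenone tert-butyl ester 9 (not isolated)
Conditions: 7 (2 equiv), (S)-2-{bis[3,5-bis(trifluoromethyl)phenyl][(trimethylsilyl)oxy]methyl}pyrrolidine (10 mol%), neat, rt; then TsOH·H2O (20 mol%), toluene, 80 °C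
Reagents that add atoms: none
Why: Iminium-activated Michael addition in which the diaryl(silyloxy)methyl group of the (S)-catalyst shields one face of the E,s-trans iminium ion, so that the acetoacetate adds to the open face of the β-carbon and sets ring carbon C1 (S in 10); acid then promotes intramolecular aldol condensation, tert-butyl ester cleavage and decarboxylation (a Robinson-type annulation).

Step 5
Reactants: 10 (2R)-1-[(1S)-5-oxocyclohex-3-en-1-yl]tridecan-2-yl acetate
Product: 11 (2R)-1-[(1S)-5,5-dimethoxycyclohex-3-en-1-yl]tridecan-2-yl acetate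
Conditions: MeOSiMe3 (2.5 equiv), Me3SiOTf (5 mol%), CH2Cl2, −78 °C; pyridine quench, NaHCO3 work-up
Reagents that add atoms: methoxytrimethylsilane, CO[Si](C)(C)C
Why: Me3SiOTf-catalysed acetalization with the silyl ether of methanol is driven by formation of hexamethyldisiloxane and runs under aprotic conditions at −78 °C, so neither conjugate addition of methanol nor migration of the C3=C4 double bond should intervene; C1 is untouched.

Step 6
Reactants: 11 (2R)-1-[(1S)-5,5-dimethoxycyclohex-3-en-1-yl]tridecan-2-yl acetate
Product: 12 (2R)-1-[(1S)-3-methoxycyclohexa-2,4-dien-1-yl]tridecan-2-yl acetate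
Conditions: Me3SiOTf (1.2 equiv), i-Pr2NEt (1.5 equiv), CH2Cl2, −20 to 0 °C; basic work-up, used promptly
Reagents that add atoms: none
Why: Me3SiOTf ionizes the allylic ketal to a methoxyallyl cation, from which the hindered amine removes the proton at C6, next to the oxocarbenium carbon (kinetic α′ deprotonation, as in the formation of cross-conjugated silyl dienol ethers from cyclohexenones with silyl triflates and amines), giving the 2-methoxy-1,3-diene under non-equilibrating, ester-compatible conditions.

Step 7
Reactants: 12 (2R)-1-[(1S)-3-methoxycyclohexa-2,4-dien-1-yl]tridecan-2-yl acetate; 13 dioxygen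
Product: 15 (2R)-1-[(1R,2S)-2-hydroxy-3-methoxy-5-oxocyclohex-3-en-1-yl]tridecan-2-yl acetate, via endoperoxide 14 (not isolated)
Conditions: O2, 5,10,15,20-tetraphenylporphyrin (1 mol%), CH2Cl2, −78 °C, white LED; then Et3N (1.2 equiv), −78 to 0 °C
Reagents that add atoms: none
Why: Energy transfer from the triplet porphyrin gives singlet oxygen, which adds in a concerted suprafacial [4+2] cycloaddition across C3 and C6 of the ring-locked s-cis diene, as in the dye-sensitized photooxygenation of cyclohexa-1,3-dienes (α-terpinene to ascaridole). The only ring closed is the six-membered 1,2-dioxine ring of the 2,3-dioxabicyclo[2.2.2]octene 14, closed by that cycloaddition with both C–O bonds on one face and opened again in the same flask. Triethylamine then removes the C3 bridgehead hydrogen as the O–O bond breaks (Kornblum–DeLaMare rearrangement), giving the C3 ketone and, after proton transfer, the C6 hydroxyl. The new C6 stereocentre (S) is controlled by the adjacent C1 stereocentre, whose side chain shields one face of the diene terminus C6 so that oxygen enters anti to it; the C3 centre formed at the same time is erased on opening. The step needs [4+2] addition over ene or [2+2] reaction (secured by the cisoid ring diene, low temperature and a non-polar solvent), anti facial selectivity (secured by the C1 substituent) and opening at C3 and not at C6 (secured by the unhindered C3–H next to the C2 methylene and by the vinylogous ester that this deprotonation creates).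

Step 8
Reactants: 15 (2R)-1-[(1R,2S)-2-hydroxy-3-methoxy-5-oxocyclohex-3-en-1-yl]tridecan-2-yl acetate
Product: 16 (1S,6R)-6-[(2R)-2-acetoxytridecyl]-2-methoxy-4-oxocyclohex-2-en-1-yl acetate
Conditions: Ac2O, pyridine, DMAP (cat.), CH2Cl2, 0 °C
Reagents that add atoms: acetic anhydride, CC(=O)OC(C)=O
Why: DMAP-catalysed acylation of the secondary C6 hydroxyl under mild, brief basic conditions caps the γ-hydroxy enone before it can isomerize to the 1,4-dione and installs the ring acetate of the target; no stereocentre is touched.

Step 9
Reactants: 16 (1S,6R)-6-[(2R)-2-acetoxytridecyl]-2-methoxy-4-oxocyclohex-2-en-1-yl acetate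
Product: 18 (1S,5R,6S)-6-[(2R)-2-acetoxytridecyl]-2-methoxy-4-oxo-5-(phenylselanyl)cyclohex-2-en-1-yl acetate, via silyl dienol ether 17 (not isolated)
Conditions: t-BuMe2SiOTf (1.2 equiv), Et3N (1.5 equiv), CH2Cl2, −78 to 0 °C; then PhSeCl (1.1 equiv), −78 °C
Reagents that add atoms: benzeneselenenyl chloride, Cl[Se]c1ccccc1; tert-butyldimethylsilyl triflate, CC(C)(C)[Si](C)(C)OS(=O)(=O)C(F)(F)F (its silyl group is present only in 17)
Why: Soft enolization (O-silylation of the vinylogous ester, then amine deprotonation at the α′ carbon C2, as in the preparation of 1-alkoxy-3-silyloxy dienes) avoids a lithium amide that would enolize the two acetates, and the selenium electrophile then attacks the diene terminus C2 anti to the adjacent C1 side chain, giving the trans arrangement (also the thermodynamically preferred one at this epimerizable carbon) with Se cis to C1–H.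

Step 10
Reactants: 18 (1S,5R,6S)-6-[(2R)-2-acetoxytridecyl]-2-methoxy-4-oxo-5-(phenylselanyl)cyclohex-2-en-1-yl acetate
Product: 19 (1S,4R,5R,6S)-6-[(2R)-2-acetoxytridecyl]-4-hydroxy-2-methoxy-5-(phenylselanyl)cyclohex-2-en-1-yl acetate
Conditions: NaBH4, CeCl3·7H2O, MeOH, −78 °C; NaHCO3 work-up
Reagents that add atoms: none
Why: Luche reduction: the small borohydride reagent adds 1,2 and axially, from the face anti to the C1 side chain (the sense of carvone to cis-carveol), so that the C3 hydroxyl becomes equatorial, trans to both the C2 selanyl and the C6 acetoxy groups (the C3 centre of the target, S there), and the acetates survive at −78 °C.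

Step 11
Reactants: 19 (1S,4R,5R,6S)-6-[(2R)-2-acetoxytridecyl]-4-hydroxy-2-methoxy-5-(phenylselanyl)cyclohex-2-en-1-yl acetate
Product: 21 (1S,4S)-6-[(2R)-2-acetoxytridecyl]-4-hydroxy-2-methoxycyclohexa-2,5-dien-1-yl acetate, via selenoxide 20 (not isolated)
Conditions: 30% H2O2 (3 equiv), pyridine (3 equiv), CH2Cl2, 0 °C to rt; NaHCO3 work-up, Et3N-deactivated silica
Reagents that add atoms: hydrogen peroxide, OO (its oxygen is present only in 20)
Why: Oxidation of the selenide to the selenoxide is followed by thermal syn-elimination through a five-membered cyclic transition state, which in β-hydroxy selenoxides runs away from the carbinol carbon and here can use only the cis C1–H, giving the C1=C2 allylic alcohol; excess peroxide oxidizes the selenenic acid on to the seleninic acid, and pyridine keeps the acid-labile methoxy-allylic alcohol buffered.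

**Compound list**

1 | dodecanal | CCCCCCCCCCCC=O | starting material
2 | (−)-B-allyldiisopinocampheylborane, (prop-2-en-1-yl)bis[(1R,2S,3R,5R)-2,6,6-trimethylbicyclo[3.1.1]heptan-3-yl]borane | C=CCB([C@@H]1C[C@@H]2C[C@H]([C@H]1C)C2(C)C)[C@@H]1C[C@@H]2C[C@H]([C@H]1C)C2(C)C | starting material
3 | (4R)-pentadec-1-en-4-ol | CCCCCCCCCCC[C@H](CC=C)O | intermediate
4 | (4R)-pentadec-1-en-4-yl acetate | CCCCCCCCCCC[C@H](CC=C)OC(C)=O | intermediate
5 | acrolein | C=CC=O | starting material
6 | (2E,5R)-1-oxohexadec-2-en-5-yl acetate | CCCCCCCCCCC[C@H](C/C=C/C=O)OC(C)=O | intermediate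
7 | tert-butyl acetoacetate | CC(=O)CC(=O)OC(C)(C)C | starting material
8 | tert-butyl (3R,5R)-5-acetoxy-2-acetyl-3-(2-oxoethyl)hexadecanoate (C2 epimers; Michael adduct) | CCCCCCCCCCC[C@H](C[C@H](CC=O)C(C(C)=O)C(=O)OC(C)(C)C)OC(C)=O | intermediate
9 | tert-butyl (6S)-6-[(2R)-2-acetoxytridecyl]-2-oxocyclohex-3-ene-1-carboxylate (C1 epimers) | CCCCCCCCCCC[C@H](C[C@@H]1CC=CC(=O)C1C(=O)OC(C)(C)C)OC(C)=O | intermediate
10 | (2R)-1-[(1S)-5-oxocyclohex-3-en-1-yl]tridecan-2-yl acetate | CCCCCCCCCCC[C@H](C[C@@H]1CC=CC(=O)C1)OC(C)=O | intermediate
11 | (2R)-1-[(1S)-5,5-dimethoxycyclohex-3-en-1-yl]tridecan-2-yl acetate | CCCCCCCCCCC[C@H](C[C@@H]1CC=CC(OC)(OC)C1)OC(C)=O | intermediate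
12 | (2R)-1-[(1S)-3-methoxycyclohexa-2,4-dien-1-yl]tridecan-2-yl acetate | CCCCCCCCCCC[C@H](C[C@@H]1CC=CC(OC)=C1)OC(C)=O | intermediate
13 | dioxygen | O=O | starting material
14 | (2R)-1-[(1S,4R,7R)-6-methoxy-2,3-dioxabicyclo[2.2.2]oct-5-en-7-yl]tridecan-2-yl acetate (peroxide bridge anti to the side chain) | CCCCCCCCCCC[C@H](C[C@@H]1C[C@H]2OO[C@@H]1C(OC)=C2)OC(C)=O | intermediate
15 | (2R)-1-[(1R,2S)-2-hydroxy-3-methoxy-5-oxocyclohex-3-en-1-yl]tridecan-2-yl acetate, that is (4S,5R)-5-[(2R)-2-acetoxytridecyl]-4-hydroxy-3-methoxycyclohex-2-en-1-one | CCCCCCCCCCC[C@H](C[C@@H]1CC(=O)C=C(OC)[C@H]1O)OC(C)=O | intermediate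
16 | (1S,6R)-6-[(2R)-2-acetoxytridecyl]-2-methoxy-4-oxocyclohex-2-en-1-yl acetate | CCCCCCCCCCC[C@H](C[C@@H]1CC(=O)C=C(OC)[C@H]1OC(C)=O)OC(C)=O | intermediate
17 | (1S,6R)-6-[(2R)-2-acetoxytridecyl]-4-[(tert-butyldimethylsilyl)oxy]-2-methoxycyclohexa-2,4-dien-1-yl acetate | CCCCCCCCCCC[C@H](C[C@@H]1C=C(O[Si](C)(C)C(C)(C)C)C=C(OC)[C@H]1OC(C)=O)OC(C)=O | intermediate
18 | (1S,5R,6S)-6-[(2R)-2-acetoxytridecyl]-2-methoxy-4-oxo-5-(phenylselanyl)cyclohex-2-en-1-yl acetate | CCCCCCCCCCC[C@H](C[C@@H]1[C@@H]([Se]c2ccccc2)C(=O)C=C(OC)[C@H]1OC(C)=O)OC(C)=O | intermediate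
19 | (1S,4R,5R,6S)-6-[(2R)-2-acetoxytridecyl]-4-hydroxy-2-methoxy-5-(phenylselanyl)cyclohex-2-en-1-yl acetate | CCCCCCCCCCC[C@H](C[C@@H]1[C@@H]([Se]c2ccccc2)[C@H](O)C=C(OC)[C@H]1OC(C)=O)OC(C)=O | intermediate
20 | (1S,4R,5R,6S)-6-[(2R)-2-acetoxytridecyl]-4-hydroxy-2-methoxy-5-(phenylseleninyl)cyclohex-2-en-1-yl acetate (both configurations at selenium) | CCCCCCCCCCC[C@H](C[C@@H]1[C@@H]([Se](=O)c2ccccc2)[C@H](O)C=C(OC)[C@H]1OC(C)=O)OC(C)=O | intermediate
21 | (1S,4S)-6-[(2R)-2-acetoxytridecyl]-4-hydroxy-2-methoxycyclohexa-2,5-dien-1-yl acetate (CNP0081579.1) | CCCCCCCCCCC[C@H](CC1=C[C@H](O)C=C(OC)[C@H]1OC(C)=O)OC(C)=O | target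

**Step count and risks**

Total step count: 11. Longest linear sequence: 11 steps (from dodecanal 1 to target 21; the other building blocks 2, 5, 7 and 13 are commercial).

Steps most likely to fail:

1. Step 7 (key step). The opening of the endoperoxide may take the wrong course: proton removal at C6 instead of C3, or amine-promoted isomerization of the γ-hydroxy enone onward to the 1,4-dione. Ene or [2+2] reaction at the enol ether and incomplete facial selectivity are further risks. Fallback, from 12 back to 15: the photooxygenation is run as before, but 14 is not treated with base. It is reduced at −78 °C to rt with thiourea in MeOH to the cis-diol (2R)-1-[(1S,2S,5R)-2,5-dihydroxy-3-methoxycyclohex-3-en-1-yl]tridecan-2-yl acetate F1. MnO2 in CH2Cl2 at rt should then oxidize the less hindered allylic C3 carbinol, whose oxidation is also favoured because it creates the vinylogous ester, which returns the route to 15.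

2. Step 6. The methoxyallyl cation may lose its proton at C2 instead of C6, which would give the linearly conjugated 1-methoxy diene, or the product may hydrolyse back to the enone on work-up. Fallback, from 10 directly to 12: kinetic deprotonation of the enone at C6 with KN(SiMe3)2 in THF–DMPU at −78 °C and O-methylation of the cross-conjugated potassium dienolate with methyl triflate at that temperature. The ketone α′-hydrogen is removed faster than the acetate α-hydrogen, and the enolate is trapped before acyl transfer can occur. No new compound is made (F0).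

3. Step 10. Facial selectivity may be poor: hydride may be delivered anti to a pseudo-axial C–Se bond (Felkin–Anh), that is from the face of the side chain, which leads to the C3 epimer. Fallback, from 18 to 19: reagent-controlled Corey–Bakshi–Shibata reduction with (S)-B-methyl-CBS-oxazaborolidine (20 mol%) and catecholborane in toluene at −78 °C. The branched, selanyl-bearing C2 is expected to act as the large group, which places hydride on the face anti to the side chain, the face the substrate itself prefers (a matched case). No new compound is made (F0).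

**Further compounds**

F1 | step 7 | (2R)-1-[(1S,2S,5R)-2,5-dihydroxy-3-methoxycyclohex-3-en-1-yl]tridecan-2-yl acetate | CCCCCCCCCCC[C@H](C[C@@H]1C[C@@H](O)C=C(OC)[C@H]1O)OC(C)=O
F0 | step 6 | none | none
F0 | step 10 | none | none
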